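Numbering (lignan): Ar–C7–C8(OH)–C9 is the half that comes from syringaldehyde and Ar'–C7'–C8'(H)–C9' is the other half. Ring A = O, C7', C8', C8, C9. Ring B = O, C7, C8, C8', C9'.
Cuts: aryl–C7' goes first, because C7' sits next to the ring A oxygen and is a latent oxocarbenium carbon whose natural partner is the free para position of 2,6-dimethoxyphenol. C7'–O(C9) and C7–O(C9') follow, and the vicinal pair C7–O / C8–OH is read as an opened C7–C8 epoxide.
This leaves an acyclic epoxy diol dimethyl acetal. It is cut at the epoxide oxygen (E-allylic alcohol), at C8'–C7' (enolate + orthoformate) and at C7=C8 (Stobbe condensation of O-benzylsyringaldehyde with dimethyl succinate).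
Forward: the chain is built linearly in steps 1–6. One acid-triggered event then closes ring B (epoxide opening), closes ring A (acetal exchange) and joins the second arene at C7'. Debenzylation ends the route.
Stereochemistry: C8' comes from the (R)-4-benzyloxazolidinone enolate alkylation. C8 and C7 come from Sharpless epoxidation with L-(+)-tartrate, and C7 is inverted in the ring B closure. C7' comes from attack on the convex face of the cis-fused, V-shaped 3,7-dioxabicyclo[3.3.0]octane.

Key step: step 7

Remark: the bicyclic methyl acetal formed in the key step is treated as a mixture of C7' anomers, which has no consequence because C7' becomes planar before the arene arrives.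

Step 1
Reactants: 1 syringaldehyde (4-hydroxy-3,5-dimethoxybenzaldehyde)
Product: 2 4-(benzyloxy)-3,5-dimethoxybenzaldehyde
Conditions: BnBr, K2CO3, DMF, 60 °C
Reagents that add atoms: benzyl bromide, BrCc1ccccc1
Why: Williamson ether synthesis on the acidic, hindered phenol; the benzyl cap survives base, TiCl4 at low temperature, hydride and peroxide, keeps this arene a weak donor so that neither the later epoxide nor the C7–O bond ionises prematurely, and leaves by hydrogenolysis at the end.

Step 2
Reactants: 2 4-(benzyloxy)-3,5-dimethoxybenzaldehyde; 3 dimethyl succinate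
Product: 4 (E)-4-[4-(benzyloxy)-3,5-dimethoxyphenyl]-3-(methoxycarbonyl)but-3-enoic acid
Conditions: NaOMe, MeOH, reflux; aq HCl work-up
Reagents that add atoms: none
Why: Stobbe condensation, the classical entry to lignan C6–C3–C3 chains, should give the E half ester (aryl trans to CO2Me, cis to the CH2 group) and at the same time tells C9 (ester) from C9' (free acid).

Step 3
Reactants: 4 Stobbe half ester; 5 (R)-4-benzyl-1,3-oxazolidin-2-one
Product: 7 N-acyl oxazolidinone of 4 (E alkene, 4R auxiliary), via mixed pivalic anhydride 6 (not isolated)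
Conditions: PivCl, Et3N, THF, −20 °C; then 5, LiCl, −20 °C → rt
Reagents that add atoms: pivaloyl chloride, CC(C)(C)C(=O)Cl (its acyl group is found only in 6)
Why: N-Acylation of an oxazolidinone through the mixed pivalic anhydride with LiCl and Et3N needs no strong base, so the activated C8' methylene and the E alkene are left alone, and attack takes place at the unhindered carbonyl of 6.

Step 4
Reactants: 7 N-acyl oxazolidinone
Product: 9 (8'S)-C8'-(dimethoxymethyl) imide (E alkene, 4R auxiliary), via chlorotitanium Z-enolate 8 (not isolated)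
Conditions: TiCl4, iPr2NEt, CH2Cl2, −78 → 0 °C; HC(OMe)3, 0 °C
Reagents that add atoms: trimethyl orthoformate, COC(OC)OC; TiCl4, Cl[Ti](Cl)(Cl)Cl (titanium and chlorine are found only in 8)
Why: Evans-type alkylation of a chelated chlorotitanium Z-enolate with an orthoester: the dienolate reacts at its alpha carbon C8' on the face turned away from the benzyl group of the (R)-auxiliary, which sets C8' (S in 9) and brings in C7' directly at the aldehyde oxidation level as its dimethyl acetal.

Step 5
Reactants: 9 alkylated imide
Product: 10 (2E,3R)-2-{[4-(benzyloxy)-3,5-dimethoxyphenyl]methylidene}-3-(dimethoxymethyl)butane-1,4-diol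
Conditions: LiAlH4, THF, −40 → 0 °C; Rochelle salt work-up
Reagents that add atoms: none
Why: LiAlH4 reduction cleaves the imide to the C9' carbinol with release of the auxiliary and reduces the conjugated ester to the allylic C9 carbinol in the same flask, whereas acetal, benzyl ether and, at or below 0 °C, the trisubstituted styrene bond are inert and C8' (now R by a priority change only) is not touched.

Step 6
Reactants: 10 allylic diol acetal
Product: 11 (2S)-2-{(2S,3S)-3-[4-(benzyloxy)-3,5-dimethoxyphenyl]-2-(hydroxymethyl)oxiran-2-yl}-3,3-dimethoxypropan-1-ol (7S,8S,8'S)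
Conditions: Ti(OiPr)4 (0.2 equiv), L-(+)-DIPT (0.25 equiv), t-BuOOH (decane), 4 Å MS, CH2Cl2, −25 °C; NaOH/brine work-up
Reagents that add atoms: tert-butyl hydroperoxide, CC(C)(C)OO
Why: Sharpless asymmetric epoxidation of an E-configured 2,3-disubstituted allylic alcohol, a well-behaved substrate class: with L-(+)-DIPT the oxygen should arrive on the face that gives the (7S,8S)-epoxide, by reagent control and against the modest bias of C8', and only the allylic C7=C8 bond is addressed.

Step 7
Reactants: 11 epoxy diol dimethyl acetal; 12 2,6-dimethoxyphenol (syringol)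
Product: 15 4-O-benzyl-8-hydroxysyringaresinol (7R,8S,7'S,8'R), via bicyclic methyl acetal 13 (not isolated), via oxocarbenium ion 14 (not isolated)
Conditions: 12 (3 equiv), BF3·OEt2 (0.3 equiv), 5 Å MS, CH2Cl2, −78 → −20 °C; Et3N quench at −20 °C
Reagents that add atoms: none
Why: The acid activates both labile sites of 11: the C9'–OH opens the epoxide at benzylic C7 from the rear (5-endo-tet, feasible because the aryl group loosens the C7–O bond, as in the acid-catalysed cyclisation of 4-aryl-3,4-epoxy alcohols to 2-aryl-3-hydroxytetrahydrofurans), which closes ring B, inverts C7 from S to R and frees the C8 tertiary alcohol in the configuration fixed in step 6, while the C9–OH replaces one methoxy group at C7' through the acyclic methoxycarbenium ion (5-exo-trig) and closes ring A to give 13. Loss of the second methoxy group gives the ring A oxocarbenium ion 14, which is intercepted at C7' by C4 of syringol in a Friedel–Crafts alkylation, the reaction type known from the arylation of furofuran lactols and 2-alkoxytetrahydrofurans with phenols. Both closures can only give the cis-fused bicycle, because steps 4 and 6 placed C7' syn to C9 and C9' syn to C7, and the four-membered alternatives (C9'–OH to C7', C8–OH to C7') do not compete. C7' is controlled by the V shape of the 3,7-dioxabicyclo[3.3.0]octane: ring B, attached through C9' on the neighbouring C8', closes the concave face, so the arene enters on the convex face, cis to H8' and to the 8-OH, which gives the 7'S exo aryl group. Regioselectivity in the arene comes from the free phenol, whose para carbon is the only unhindered position conjugated with OH (both ortho positions carry OMe, C3 and C5 are flanked by OMe, and O-alkylation to the aryl acetal is reversible under acid). Chemoselectivity rests on the benzyl cap of the first arene, which keeps the C7–O bond of ring B far less ionisable than the acetal, on the intramolecular epoxide opening outrunning attack by syringol at −78 °C, and on the early basic quench, which forestalls re-ionisation at C7' or loss of water towards a furan.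

Step 8
Reactants: 15 4-O-benzyl-8-hydroxysyringaresinol
Product: 16 8-hydroxysyringaresinol, (3R,3aS,6S,6aR)-3,6-bis(4-hydroxy-3,5-dimethoxyphenyl)tetrahydro-1H,3H-furo[3,4-c]furan-3a(4H)-ol
Conditions: H2 (1 atm), 10 % Pd/C, EtOAc–EtOH, rt, stopped at full conversion
Reagents that add atoms: none
Why: Hydrogenolysis of the aryl benzyl ether over Pd/C at 1 atm should be much faster than that of the ring C7–O and C7'–O bonds, so that brief exposure frees the second phenol without touching a stereocentre.

Compound list
1 | syringaldehyde | COc1cc(C=O)cc(OC)c1O | starting material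
2 | 4-(benzyloxy)-3,5-dimethoxybenzaldehyde | COc1cc(C=O)cc(OC)c1OCc1ccccc1 | intermediate
3 | dimethyl succinate | COC(=O)CCC(=O)OC | starting material
4 | (E)-4-[4-(benzyloxy)-3,5-dimethoxyphenyl]-3-(methoxycarbonyl)but-3-enoic acid | COC(=O)/C(CC(=O)O)=C/c1cc(OC)c(OCc2ccccc2)c(OC)c1 | intermediate
5 | (R)-4-benzyl-1,3-oxazolidin-2-one | O=C1N[C@H](Cc2ccccc2)CO1 | starting material
6 | mixed pivalic anhydride of 4 | COC(=O)/C(CC(=O)OC(=O)C(C)(C)C)=C/c1cc(OC)c(OCc2ccccc2)c(OC)c1 | intermediate
7 | methyl (E)-2-{2-[(4R)-4-benzyl-2-oxo-1,3-oxazolidin-3-yl]-2-oxoethyl}-3-[4-(benzyloxy)-3,5-dimethoxyphenyl]prop-2-enoate | COC(=O)/C(CC(=O)N1[C@H](Cc2ccccc2)COC1=O)=C/c1cc(OC)c(OCc2ccccc2)c(OC)c1 | intermediate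
8 | trichlorotitanium Z-enolate of 7 | COC(=O)/C(=C/c1cc(OC)c(OCc2ccccc2)c(OC)c1)/C=C(\O[Ti](Cl)(Cl)Cl)N1[C@H](Cc2ccccc2)COC1=O | intermediate
9 | methyl (E)-2-{(2S)-1-[(4R)-4-benzyl-2-oxo-1,3-oxazolidin-3-yl]-3,3-dimethoxy-1-oxopropan-2-yl}-3-[4-(benzyloxy)-3,5-dimethoxyphenyl]prop-2-enoate | COC(=O)/C(=C/c1cc(OC)c(OCc2ccccc2)c(OC)c1)[C@@H](C(OC)OC)C(=O)N1[C@H](Cc2ccccc2)COC1=O | intermediate
10 | (2E,3R)-2-{[4-(benzyloxy)-3,5-dimethoxyphenyl]methylidene}-3-(dimethoxymethyl)butane-1,4-diol | OC[C@H](C(OC)OC)/C(CO)=C\c1cc(OC)c(OCc2ccccc2)c(OC)c1 | intermediate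
11 | (2S)-2-{(2S,3S)-3-[4-(benzyloxy)-3,5-dimethoxyphenyl]-2-(hydroxymethyl)oxiran-2-yl}-3,3-dimethoxypropan-1-ol | OC[C@H](C(OC)OC)[C@@]1(CO)O[C@H]1c2cc(OC)c(OCc3ccccc3)c(OC)c2 | intermediate
12 | 2,6-dimethoxyphenol (syringol) | COc1cccc(OC)c1O | starting material
13 | (3R,3aS,6aS)-3-[4-(benzyloxy)-3,5-dimethoxyphenyl]-6-methoxytetrahydro-1H,3H-furo[3,4-c]furan-3a(4H)-ol, both C7' anomers | COC1OC[C@]2(O)[C@@H](c3cc(OC)c(OCc4ccccc4)c(OC)c3)OC[C@H]12 | intermediate
14 | ring A oxocarbenium ion derived from 13 (7R,8S,8'S) | C1=[O+]C[C@]2(O)[C@@H](c3cc(OC)c(OCc4ccccc4)c(OC)c3)OC[C@H]12 | intermediate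
15 | 4-O-benzyl-8-hydroxysyringaresinol (7R,8S,7'S,8'R) | COc1cc([C@H]2OC[C@]3(O)[C@@H](c4cc(OC)c(OCc5ccccc5)c(OC)c4)OC[C@H]23)cc(OC)c1O | intermediate
16 | 8-hydroxysyringaresinol (7R,8S,7'S,8'R) | COc1cc([C@H]2OC[C@]3(O)[C@@H](c4cc(OC)c(O)c(OC)c4)OC[C@H]23)cc(OC)c1O | target

Total step count: 8. Longest linear sequence: 8 steps (1 → 16).

Steps most likely to fail

Step 7.
- What may go wrong: syringol may attack through C3 instead of C4. The new p-hydroxybenzylic C7'–O bond may re-ionise, with epimerisation or a second arylation. Ion 14 may lose a proton and then dehydrate towards a furan.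
- Fallback (sets out from 11, comes back at 16): 11 is cyclised alone with catalytic camphorsulfonic acid in CH2Cl2 at 0 °C, and the bicyclic methyl acetal 13 is now isolated. Exchange with benzenesulfinic acid (CaCl2, CH2Cl2) gives the C7' phenyl sulfone F1.
- Commercial 4-bromo-2,6-dimethoxyphenol is benzylated (BnBr, K2CO3) to 2-(benzyloxy)-5-bromo-1,3-dimethoxybenzene F2. Mg in THF turns this into the aryl Grignard reagent F3, and ZnBr2 turns that into the arylzinc bromide F4.
- F4 displaces the sulfinate of F1 from the convex face. The carbon–carbon bond can form only at the metal-bearing carbon, so the regiochemical question disappears. No acid is present that could re-ionise the product, 4,4'-di-O-benzyl-8-hydroxysyringaresinol F5.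
- Hydrogenolysis of both benzyl ethers under the conditions of step 8 gives 16.

Step 6.
- What may go wrong: facial selectivity may erode, because the tartrate complex must deliver oxygen to the alkene face that carries the dimethoxymethyl group in the A(1,3)-minimised conformer. The 1,4-diol may bind to titanium and slow the reaction. The epoxide may open prematurely.
- Fallback (sets out from 10, comes back at 13): 10 is first closed with catalytic PPTS in CH2Cl2 to the monocyclic ring A methyl acetal F6. In F6 the alkene is exocyclic and the required face is the open one, anti to the C9' hydroxymethyl group on the neighbouring C8'.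
- Epoxidation with dimethyldioxirane in acetone at −20 °C, under substrate control alone, gives the spiro epoxide F7. Under the conditions of step 7, F7 closes ring B to 13 and goes on to 15.

Step 4.
- What may go wrong: the beta,beta-dimethoxy imide may lose methanol. The dienolate may react at its gamma carbon. The crowded central benzyl ether may be cleaved by TiCl4. C8' may epimerise.
- Fallback (sets out from 4, comes back at 10): 4 is coupled with 1,3-thiazolidine-2-thione (EDC·HCl, DMAP, CH2Cl2) to the achiral N-acyl thiazolidinethione F8.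
- A catalytic enantioselective orthoester alkylation follows, by soft enolisation with (Tol-BINAP)Ni(OTf)2 (10 mol %, the ligand antipode that leads to the S product), 2,6-lutidine, BF3·OEt2 and HC(OMe)3 in CH2Cl2 at −78 °C. It gives the dimethyl acetal F9 under catalyst control, without TiCl4 and with a much weaker base.
- LiAlH4 then reduces the thioimide and the ester to 10.

Further compounds
F1 | step 7 | (3R,3aS,6aS)-3-[4-(benzyloxy)-3,5-dimethoxyphenyl]-6-(phenylsulfonyl)tetrahydro-1H,3H-furo[3,4-c]furan-3a(4H)-ol | O=S(=O)(c1ccccc1)C1OC[C@]2(O)[C@@H](c3cc(OC)c(OCc4ccccc4)c(OC)c3)OC[C@H]12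
F2 | step 7 | 2-(benzyloxy)-5-bromo-1,3-dimethoxybenzene | COc1cc(Br)cc(OC)c1OCc1ccccc1
F3 | step 7 | [4-(benzyloxy)-3,5-dimethoxyphenyl]magnesium bromide | COc1cc([Mg]Br)cc(OC)c1OCc1ccccc1
F4 | step 7 | [4-(benzyloxy)-3,5-dimethoxyphenyl]zinc bromide | COc1cc([Zn]Br)cc(OC)c1OCc1ccccc1
F5 | step 7 | 4,4'-di-O-benzyl-8-hydroxysyringaresinol (7R,8S,7'S,8'R) | COc1cc([C@H]2OC[C@]3(O)[C@@H](c4cc(OC)c(OCc5ccccc5)c(OC)c4)OC[C@H]23)cc(OC)c1OCc1ccccc1
F6 | step 6 | [(3R,4E)-4-{[4-(benzyloxy)-3,5-dimethoxyphenyl]methylidene}-2-methoxyoxolan-3-yl]methanol, both anomers | COC1OC/C(=C/c2cc(OC)c(OCc3ccccc3)c(OC)c2)[C@@H]1CO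
F7 | step 6 | {2-[4-(benzyloxy)-3,5-dimethoxyphenyl]-6-methoxy-1,5-dioxaspiro[2.4]heptan-7-yl}methanol (7S,8S,8'S in lignan numbering), both anomers | COC1OC[C@@]2(O[C@H]2c3cc(OC)c(OCc4ccccc4)c(OC)c3)[C@@H]1CO
F8 | step 4 | methyl (E)-3-[4-(benzyloxy)-3,5-dimethoxyphenyl]-2-[2-oxo-2-(2-thioxo-1,3-thiazolidin-3-yl)ethyl]prop-2-enoate | COC(=O)/C(CC(=O)N1CCSC1=S)=C/c1cc(OC)c(OCc2ccccc2)c(OC)c1
F9 | step 4 | methyl (E)-3-[4-(benzyloxy)-3,5-dimethoxyphenyl]-2-[(2S)-3,3-dimethoxy-1-oxo-1-(2-thioxo-1,3-thiazolidin-3-yl)propan-2-yl]prop-2-enoate | COC(=O)/C(=C/c1cc(OC)c(OCc2ccccc2)c(OC)c1)[C@@H](C(OC)OC)C(=O)N1CCSC1=S
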